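**Plan**

- The retrosynthesis first removes three O-benzyl groups, then cuts the O1–C8a bond of the pyran ring. O1 is an aryl alkyl ether: its benzylic C2–O1 bond would ionise easily, but the aryl C8a–O1 bond on ring A can be forged by palladium from a C2 hydroxyl and a C8a triflate without touching C2 or C3.
- The open chain is then cut at C2–H (ketone), at C2–ring B (Weinreb amide plus aryl Grignard) and at C3–C4 (glycolate alkylation). The ring A benzyl bromide is traced back through its triflate, formyl group and the CH2–aryl bond of the bibenzyl.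
- Forward: B-alkyl Suzuki coupling gives the bibenzyl; formylation, ortho-demethylation, triflation, reduction and bromination give bromide 10. C4–C3 is joined first, then C2–ring B. The pyran ring is the only ring made and is closed in the penultimate step.
- Stereochemistry: C3 comes from the (R)-4-benzyloxazolidinone auxiliary in the glycolate alkylation. C2 comes from chelation-controlled Zn(BH4)2 reduction (1,2-anti) and is carried with retention through the ring closure.

Key step: step 12

Remark: chroman numbering (O1, C2, C3, C4, C4a to C8a) is used throughout; ring A is the benzo ring and ring B the aryl group on C2. Compounds 1, 2, 11, 12 and 18 are taken to be catalogue compounds.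

**Route**

Step 1
Reactants: 1 3,5-dimethoxystyrene; 2 1-(benzyloxy)-3-bromobenzene
Product: 4 1-[2-(3-benzyloxyphenyl)ethyl]-3,5-dimethoxybenzene, via B-alkyl-9-BBN 3 (not isolated)
Conditions: 9-BBN, THF, 0 °C to rt; then 2, PdCl2(dppf) (dppf = 1,1'-bis(diphenylphosphino)ferrocene, 3 mol %), aq K3PO4, DMF, 60 °C
Reagents that add atoms: none
Why: Anti-Markovnikov hydroboration of the styrene gives the primary alkylborane, which should undergo B-alkyl Suzuki–Miyaura coupling with the aryl bromide while the benzyl ether stays inert.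

Step 2
Reactants: 4 1-[2-(3-benzyloxyphenyl)ethyl]-3,5-dimethoxybenzene
Product: 6 2-[2-(3-benzyloxyphenyl)ethyl]-4,6-dimethoxybenzaldehyde, via iminium chloride 5 (not isolated)
Conditions: POCl3, DMF, 0 to 70 °C; then H2O
Reagents that add atoms: N,N-dimethylformamide, CN(C)C=O; water, O
Why: Vilsmeier–Haack formylation should attack the dimethoxy ring at the position ortho to one methoxy group, para to the other and next to the ethylene chain (the two such positions are equivalent), as orcinol dimethyl ether does, while the mono-alkoxy side-chain ring is too weakly activated to compete.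

Step 3
Reactants: 6 2-[2-(3-benzyloxyphenyl)ethyl]-4,6-dimethoxybenzaldehyde
Product: 7 2-[2-(3-benzyloxyphenyl)ethyl]-6-hydroxy-4-methoxybenzaldehyde
Conditions: MgI2·OEt2, toluene/Et2O, 80 °C; then dilute aq HCl
Reagents that add atoms: none
Why: Chelation of MgI2 between the formyl oxygen and the ortho methoxy oxygen directs iodide to that methyl group only (chelation-assisted ether cleavage), so the para methoxy group and the non-chelating benzyl ether should survive.

Step 4
Reactants: 7 2-[2-(3-benzyloxyphenyl)ethyl]-6-hydroxy-4-methoxybenzaldehyde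
Product: 8 3-[2-(3-benzyloxyphenyl)ethyl]-2-formyl-5-methoxyphenyl trifluoromethanesulfonate
Conditions: Tf2O, pyridine, CH2Cl2, 0 °C
Reagents that add atoms: trifluoromethanesulfonic anhydride, O=S(=O)(OS(=O)(=O)C(F)(F)F)C(F)(F)F
Why: O-Sulfonylation of a salicylaldehyde phenol with triflic anhydride and pyridine is routine and installs the leaving group later needed at C8a.

Step 5
Reactants: 8 3-[2-(3-benzyloxyphenyl)ethyl]-2-formyl-5-methoxyphenyl trifluoromethanesulfonate
Product: 9 3-[2-(3-benzyloxyphenyl)ethyl]-2-(hydroxymethyl)-5-methoxyphenyl trifluoromethanesulfonate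
Conditions: NaBH4, MeOH/THF, 0 °C
Reagents that add atoms: none
Why: Borohydride reduction of the aldehyde is chemoselective, and aryl triflates and benzyl ethers are stable to NaBH4 at 0 °C.

Step 6
Reactants: 9 3-[2-(3-benzyloxyphenyl)ethyl]-2-(hydroxymethyl)-5-methoxyphenyl trifluoromethanesulfonate
Product: 10 3-[2-(3-benzyloxyphenyl)ethyl]-2-(bromomethyl)-5-methoxyphenyl trifluoromethanesulfonate
Conditions: PBr3, CH2Cl2, 0 °C
Reagents that add atoms: phosphorus tribromide, BrP(Br)Br
Why: Conversion of a benzylic alcohol into the bromide with PBr3 is standard, and the para methoxy group makes the bromide a reactive SN2 partner for the next coupling (it is used without storage).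

Step 7
Reactants: 11 (R)-4-benzyloxazolidin-2-one; 12 (benzyloxy)acetyl chloride
Product: 14 (R)-4-benzyl-3-[(benzyloxy)acetyl]oxazolidin-2-one, via lithium oxazolidinide 13 (not isolated)
Conditions: n-BuLi, THF, −78 °C; then 12, −78 to 0 °C
Reagents that add atoms: none
Why: N-Acylation of the lithiated oxazolidinone with an acid chloride is the standard preparation of Evans glycolate imides.

Step 8
Reactants: 14 (R)-4-benzyl-3-[(benzyloxy)acetyl]oxazolidin-2-one; 10 3-[2-(3-benzyloxyphenyl)ethyl]-2-(bromomethyl)-5-methoxyphenyl trifluoromethanesulfonate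
Product: 16 (R)-4-benzyl-3-[(2S)-2-(benzyloxy)-3-{2-[2-(3-benzyloxyphenyl)ethyl]-4-methoxy-6-[(trifluoromethylsulfonyl)oxy]phenyl}propanoyl]oxazolidin-2-one, via sodium enolate 15 (not isolated)
Conditions: NaN(SiMe3)2, THF, −78 °C; then 10, −78 to −40 °C (enolate in excess)
Reagents that add atoms: none
Why: Evans glycolate alkylation: the chelated Z sodium enolate is alkylated by the benzylic bromide on the face opposite the C4 benzyl group of the auxiliary, which sets the (S) centre that becomes C3 and forms the C3–C4 bond.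

Step 9
Reactants: 16 (R)-4-benzyl-3-[(2S)-2-(benzyloxy)-3-{2-[2-(3-benzyloxyphenyl)ethyl]-4-methoxy-6-[(trifluoromethylsulfonyl)oxy]phenyl}propanoyl]oxazolidin-2-one
Product: 17 (2S)-2-(benzyloxy)-3-{2-[2-(3-benzyloxyphenyl)ethyl]-4-methoxy-6-[(trifluoromethylsulfonyl)oxy]phenyl}-N-methoxy-N-methylpropanamide
Conditions: MeNH(OMe)·HCl, AlMe3, CH2Cl2, −10 to 0 °C; then aq potassium sodium tartrate
Reagents that add atoms: N,O-dimethylhydroxylamine hydrochloride, CNOC.Cl
Why: Weinreb transamination of an N-acyloxazolidinone with the aluminium amide attacks the exocyclic carbonyl, aided by the α-alkoxy group, and releases the auxiliary without touching the α-centre or the triflate.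

Step 10
Reactants: 17 (2S)-2-(benzyloxy)-3-{2-[2-(3-benzyloxyphenyl)ethyl]-4-methoxy-6-[(trifluoromethylsulfonyl)oxy]phenyl}-N-methoxy-N-methylpropanamide; 18 1-(benzyloxy)-4-bromo-2-methoxybenzene
Product: 21 (2S)-2-(benzyloxy)-1-(4-benzyloxy-3-methoxyphenyl)-3-{2-[2-(3-benzyloxyphenyl)ethyl]-4-methoxy-6-[(trifluoromethylsulfonyl)oxy]phenyl}propan-1-one, via arylmagnesium bromide 19 (not isolated), via tetrahedral magnesium adduct 20 (not isolated)
Conditions: 18, Mg, THF, 40 °C; then 17, THF, −20 to 0 °C; then dilute aq HCl, 0 °C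
Reagents that add atoms: none
Why: Weinreb ketone synthesis: the chelated tetrahedral adduct prevents over-addition and enolisation, and at or below 0 °C the aryl Grignard reagent should add to the amide faster than it attacks the sulfonyl group of the aryl triflate.

Step 11
Reactants: 21 (2S)-2-(benzyloxy)-1-(4-benzyloxy-3-methoxyphenyl)-3-{2-[2-(3-benzyloxyphenyl)ethyl]-4-methoxy-6-[(trifluoromethylsulfonyl)oxy]phenyl}propan-1-one
Product: 22 (1R,2S)-2-(benzyloxy)-1-(4-benzyloxy-3-methoxyphenyl)-3-{2-[2-(3-benzyloxyphenyl)ethyl]-4-methoxy-6-[(trifluoromethylsulfonyl)oxy]phenyl}propan-1-ol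
Conditions: Zn(BH4)2, Et2O/THF, −30 to 0 °C; then H2O
Reagents that add atoms: none
Why: Chelation-controlled (Cram chelate) reduction: zinc bridges the ketone and benzyloxy oxygens and hydride arrives on the face away from the C4 methylene, which should give the 1,2-anti alcohol with the (R) centre that becomes C2.

Step 12
Reactants: 22 (1R,2S)-2-(benzyloxy)-1-(4-benzyloxy-3-methoxyphenyl)-3-{2-[2-(3-benzyloxyphenyl)ethyl]-4-methoxy-6-[(trifluoromethylsulfonyl)oxy]phenyl}propan-1-ol
Product: 23 (2R,3S)-3-(benzyloxy)-2-(4-benzyloxy-3-methoxyphenyl)-5-[2-(3-benzyloxyphenyl)ethyl]-7-methoxychroman (tri-O-benzyl shanciol B)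
Conditions: Pd(OAc)2 (5 mol %), 2-di-tert-butylphosphino-2',4',6'-triisopropylbiphenyl (10 mol %), K3PO4, toluene, 80 °C
Reagents that add atoms: none
Why: Zerovalent palladium formed from Pd(OAc)2 and the bulky biarylphosphine inserts into the C8a–OTf bond, phosphate-assisted exchange of triflate for the C2 alkoxide gives an aryl(alkoxo) complex of divalent palladium, and C–O reductive elimination forms O1–C8a. The closest known reaction is the intramolecular Buchwald–Hartwig etherification that converts 3-(2-halophenyl)propanols bearing secondary hydroxyl groups into chromans. The pyran ring closes as a six-membered ring by reductive elimination from a seven-membered oxapalladacycle, the O-arylation counterpart of a 6-exo closure onto C8a. No stereocentre is created: C3 and C2 come from steps 8 and 11, and because the benzylic C2–O bond is never broken the (1R,2S) alcohol should map with retention onto the (2R,3S) chroman. The step needs reductive elimination to outrun β-hydride elimination of the benzylic alkoxide, which the di-tert-butyl biarylphosphine secures, and it needs only the C2 oxygen to react, which the benzyl ether on the C3 oxygen secures by excluding five-membered closure. Anhydrous K3PO4 in toluene is chosen so that the triflate is not cleaved before oxidative addition.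

Step 13
Reactants: 23 (2R,3S)-3-(benzyloxy)-2-(4-benzyloxy-3-methoxyphenyl)-5-[2-(3-benzyloxyphenyl)ethyl]-7-methoxychroman
Product: 24 shanciol B, (2R,3S)-2-(4-hydroxy-3-methoxyphenyl)-5-[2-(3-hydroxyphenyl)ethyl]-7-methoxychroman-3-ol
Conditions: H2 (1 atm), Pd(OH)2/C, EtOAc/MeOH, rt
Reagents that add atoms: none
Why: Hydrogenolysis of the two aryl benzyl ethers and the C3 benzyl ether over Pd(OH)2/C is the usual final step of flavan-3-ol syntheses and should leave the cyclic C2–O1 ether and both stereocentres intact at 1 atm and room temperature.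

**Compound list**

1 | 3,5-dimethoxystyrene | C=Cc1cc(OC)cc(OC)c1 | starting material
2 | 1-(benzyloxy)-3-bromobenzene | Brc1cccc(OCc2ccccc2)c1 | starting material
3 | 9-[2-(3,5-dimethoxyphenyl)ethyl]-9-borabicyclo[3.3.1]nonane (formed in the flask, not isolated) | COc1cc(CCB2C3CCCC2CCC3)cc(OC)c1 | intermediate
4 | 1-[2-(3-benzyloxyphenyl)ethyl]-3,5-dimethoxybenzene | COc1cc(CCc2cccc(OCc3ccccc3)c2)cc(OC)c1 | intermediate
5 | N-{2-[2-(3-benzyloxyphenyl)ethyl]-4,6-dimethoxybenzylidene}-N-methylmethanaminium chloride (formed in the flask, not isolated) | COc1cc(CCc2cccc(OCc3ccccc3)c2)c(C=[N+](C)C)c(OC)c1.[Cl-] | intermediate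
6 | 2-[2-(3-benzyloxyphenyl)ethyl]-4,6-dimethoxybenzaldehyde | COc1cc(CCc2cccc(OCc3ccccc3)c2)c(C=O)c(OC)c1 | intermediate
7 | 2-[2-(3-benzyloxyphenyl)ethyl]-6-hydroxy-4-methoxybenzaldehyde | COc1cc(CCc2cccc(OCc3ccccc3)c2)c(C=O)c(O)c1 | intermediate
8 | 3-[2-(3-benzyloxyphenyl)ethyl]-2-formyl-5-methoxyphenyl trifluoromethanesulfonate | COc1cc(CCc2cccc(OCc3ccccc3)c2)c(C=O)c(OS(=O)(=O)C(F)(F)F)c1 | intermediate
9 | 3-[2-(3-benzyloxyphenyl)ethyl]-2-(hydroxymethyl)-5-methoxyphenyl trifluoromethanesulfonate | COc1cc(CCc2cccc(OCc3ccccc3)c2)c(CO)c(OS(=O)(=O)C(F)(F)F)c1 | intermediate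
10 | 3-[2-(3-benzyloxyphenyl)ethyl]-2-(bromomethyl)-5-methoxyphenyl trifluoromethanesulfonate | COc1cc(CCc2cccc(OCc3ccccc3)c2)c(CBr)c(OS(=O)(=O)C(F)(F)F)c1 | intermediate
11 | (R)-4-benzyloxazolidin-2-one | O=C1N[C@H](Cc2ccccc2)CO1 | starting material
12 | (benzyloxy)acetyl chloride | O=C(Cl)COCc1ccccc1 | starting material
13 | lithium salt of (R)-4-benzyloxazolidin-2-one (formed in the flask, not isolated) | [Li+].O=C1[N-][C@H](Cc2ccccc2)CO1 | intermediate
14 | (R)-4-benzyl-3-[(benzyloxy)acetyl]oxazolidin-2-one | O=C(COCc1ccccc1)N1C(=O)OC[C@H]1Cc1ccccc1 | intermediate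
15 | sodium (Z)-enolate of 14 (formed in the flask, not isolated) | [Na+].[O-]/C(=C\OCc1ccccc1)N1C(=O)OC[C@H]1Cc1ccccc1 | intermediate
16 | (R)-4-benzyl-3-[(2S)-2-(benzyloxy)-3-{2-[2-(3-benzyloxyphenyl)ethyl]-4-methoxy-6-[(trifluoromethylsulfonyl)oxy]phenyl}propanoyl]oxazolidin-2-one | COc1cc(CCc2cccc(OCc3ccccc3)c2)c(C[C@H](OCc4ccccc4)C(=O)N5C(=O)OC[C@H]5Cc6ccccc6)c(OS(=O)(=O)C(F)(F)F)c1 | intermediate
17 | (2S)-2-(benzyloxy)-3-{2-[2-(3-benzyloxyphenyl)ethyl]-4-methoxy-6-[(trifluoromethylsulfonyl)oxy]phenyl}-N-methoxy-N-methylpropanamide | COc1cc(CCc2cccc(OCc3ccccc3)c2)c(C[C@H](OCc4ccccc4)C(=O)N(C)OC)c(OS(=O)(=O)C(F)(F)F)c1 | intermediate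
18 | 1-(benzyloxy)-4-bromo-2-methoxybenzene | COc1cc(Br)ccc1OCc1ccccc1 | starting material
19 | 4-benzyloxy-3-methoxyphenylmagnesium bromide (formed in the flask, not isolated) | COc1cc([Mg]Br)ccc1OCc1ccccc1 | intermediate
20 | bromomagnesium alkoxide of the N-methoxy-N-methyl hemiaminal from 17 and 19 (formed in the flask, not isolated) | COc1cc(CCc2cccc(OCc3ccccc3)c2)c(C[C@H](OCc4ccccc4)C(O[Mg]Br)(N(C)OC)c5ccc(OCc6ccccc6)c(OC)c5)c(OS(=O)(=O)C(F)(F)F)c1 | intermediate
21 | (2S)-2-(benzyloxy)-1-(4-benzyloxy-3-methoxyphenyl)-3-{2-[2-(3-benzyloxyphenyl)ethyl]-4-methoxy-6-[(trifluoromethylsulfonyl)oxy]phenyl}propan-1-one | COc1cc(CCc2cccc(OCc3ccccc3)c2)c(C[C@H](OCc4ccccc4)C(=O)c5ccc(OCc6ccccc6)c(OC)c5)c(OS(=O)(=O)C(F)(F)F)c1 | intermediate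
22 | (1R,2S)-2-(benzyloxy)-1-(4-benzyloxy-3-methoxyphenyl)-3-{2-[2-(3-benzyloxyphenyl)ethyl]-4-methoxy-6-[(trifluoromethylsulfonyl)oxy]phenyl}propan-1-ol | COc1cc(CCc2cccc(OCc3ccccc3)c2)c(C[C@H](OCc4ccccc4)[C@H](O)c5ccc(OCc6ccccc6)c(OC)c5)c(OS(=O)(=O)C(F)(F)F)c1 | intermediate
23 | (2R,3S)-3-(benzyloxy)-2-(4-benzyloxy-3-methoxyphenyl)-5-[2-(3-benzyloxyphenyl)ethyl]-7-methoxychroman | COc1cc(CCc2cccc(OCc3ccccc3)c2)c2c(c1)O[C@H](c1ccc(OCc3ccccc3)c(OC)c1)[C@@H](OCc1ccccc1)C2 | intermediate
24 | shanciol B, (2R,3S)-2-(4-hydroxy-3-methoxyphenyl)-5-[2-(3-hydroxyphenyl)ethyl]-7-methoxychroman-3-ol | COc1cc(CCc2cccc(O)c2)c2c(c1)O[C@H](c1ccc(O)c(OC)c1)[C@@H](O)C2 | target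

**Count and risks**

Total step count: 13. Longest linear sequence: 12 steps (steps 1 to 6 and 8 to 13, from 1 to 24); step 7 prepares the glycolate imide.

Steps most likely to fail:

Step 12. β-Hydride elimination from the benzylic palladium alkoxide, or base-induced loss of the triflate before oxidative addition, may outpace C–O reductive elimination. The fallback sets out from 22 and comes back at 23, and it forms the other ether bond instead. The triflate would be cleaved with Et4NOH in aqueous dioxane to the phenol (1R,2S)-2-(benzyloxy)-1-(4-benzyloxy-3-methoxyphenyl)-3-{2-[2-(3-benzyloxyphenyl)ethyl]-6-hydroxy-4-methoxyphenyl}propan-1-ol F1. F1 would then be cyclised with a catalytic sulfonic acid (p-TsOH, CH2Cl2, rt). The para-benzyloxy-stabilised benzylic cation at C2 is trapped by the phenol, and under these reversible conditions the diequatorial 2,3-trans chroman 23 should predominate, with C3 as the controlling centre. Any cis isomer would be removed by chromatography.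

Step 10. The Grignard reagent may attack the sulfonyl sulfur of the aryl triflate, or addition to the amide may be too slow at the temperature that protects the triflate. The fallback sets out from 16 and comes back at 21, and it moves the aryl addition to −78 °C. Reductive removal of the auxiliary with LiBH4 (THF, MeOH, 0 °C) would give (2S)-2-(benzyloxy)-3-{2-[2-(3-benzyloxyphenyl)ethyl]-4-methoxy-6-[(trifluoromethylsulfonyl)oxy]phenyl}propan-1-ol F2. Dess–Martin oxidation would give (2S)-2-(benzyloxy)-3-{2-[2-(3-benzyloxyphenyl)ethyl]-4-methoxy-6-[(trifluoromethylsulfonyl)oxy]phenyl}propanal F3. Addition of 19 at −78 °C would give (2S)-2-(benzyloxy)-1-(4-benzyloxy-3-methoxyphenyl)-3-{2-[2-(3-benzyloxyphenyl)ethyl]-4-methoxy-6-[(trifluoromethylsulfonyl)oxy]phenyl}propan-1-ol as a mixture of C1 epimers F4. A second Dess–Martin oxidation would converge both epimers on ketone 21.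

Step 3. The aryl benzyl ether may be cleaved alongside the chelated methyl ether, or demethylation may stall. The fallback sets out from 6 and comes back at 7, and it replaces selective cleavage by exhaustive cleavage and selective re-protection. BCl3 (CH2Cl2, −78 to 0 °C) would remove both the ortho methyl group and the benzyl group but not the para methyl group, giving 2-hydroxy-6-[2-(3-hydroxyphenyl)ethyl]-4-methoxybenzaldehyde F5. One equivalent of BnBr with K2CO3 in acetone would then benzylate only the phenol that is not hydrogen-bonded to the aldehyde, returning 7.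

Further compounds
F1 | step 12 | (1R,2S)-2-(benzyloxy)-1-(4-benzyloxy-3-methoxyphenyl)-3-{2-[2-(3-benzyloxyphenyl)ethyl]-6-hydroxy-4-methoxyphenyl}propan-1-ol | COc1cc(CCc2cccc(OCc3ccccc3)c2)c(C[C@H](OCc4ccccc4)[C@H](O)c5ccc(OCc6ccccc6)c(OC)c5)c(O)c1
F2 | step 10 | (2S)-2-(benzyloxy)-3-{2-[2-(3-benzyloxyphenyl)ethyl]-4-methoxy-6-[(trifluoromethylsulfonyl)oxy]phenyl}propan-1-ol | COc1cc(CCc2cccc(OCc3ccccc3)c2)c(C[C@H](OCc4ccccc4)CO)c(OS(=O)(=O)C(F)(F)F)c1
F3 | step 10 | (2S)-2-(benzyloxy)-3-{2-[2-(3-benzyloxyphenyl)ethyl]-4-methoxy-6-[(trifluoromethylsulfonyl)oxy]phenyl}propanal | COc1cc(CCc2cccc(OCc3ccccc3)c2)c(C[C@H](OCc4ccccc4)C=O)c(OS(=O)(=O)C(F)(F)F)c1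
F4 | step 10 | (2S)-2-(benzyloxy)-1-(4-benzyloxy-3-methoxyphenyl)-3-{2-[2-(3-benzyloxyphenyl)ethyl]-4-methoxy-6-[(trifluoromethylsulfonyl)oxy]phenyl}propan-1-ol, mixture of C1 epimers | COc1cc(CCc2cccc(OCc3ccccc3)c2)c(C[C@H](OCc4ccccc4)C(O)c5ccc(OCc6ccccc6)c(OC)c5)c(OS(=O)(=O)C(F)(F)F)c1
F5 | step 3 | 2-hydroxy-6-[2-(3-hydroxyphenyl)ethyl]-4-methoxybenzaldehyde | COc1cc(CCc2cccc(O)c2)c(C=O)c(O)c1
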